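## Structural features

Numbering used below: decalin C1–C10; chain C11–C16 from C9; butenolide C17 (β-carbon), C18 (α-CH), C19 (C=O), C20 (OCH2); C21 is the hydroxymethyl carbon on C13. The target is a bicyclic sesterterpenoid: a trans-fused decalin (ring A with the C4 gem-dimethyl group, ring B with the tetrasubstituted C8=C9 alkene and methyl groups on C8 and C10) joined through the C11–C12 ethylene to a conjugated triene that ends in a 4-substituted furan-2(5H)-one. It has only two stereocentres, the adjacent ring-fusion carbons C5 (S, α-H) and C10 (S, β-CH3), and these are the ones present in commercial (+)-sclareolide. The rest of the stereochemistry is two alkene geometries: C13=C14 is trisubstituted with C12 cis to C15 and the hydroxymethyl group trans (13E), and C15=C16 is Z, lying between C14 and the lactone carbon C17. The (Z)-dienyl butenolide is fragile: light, iodine or reversible conjugate addition can isomerise it, base can deprotonate C20, and hydrides or hard nucleophiles attack the lactone; the C8=C9 alkene can migrate or trigger cationic 1,2-shifts in strong acid. The real difficulty is therefore not the ring system but joining the chain to a lactone-bearing terminus while fixing both geometries of the C13–C16 diene, and, secondarily, placing the ring B alkene cleanly at C8=C9. The feature exploited is that C14, C15, C16 and C17 are four contiguous sp2 carbons with a cis C15=C16 bond and with the oxygenated carbon C20 on C17: this is the carbon skeleton of a 2-furfuryl unit whose ring oxygen bridges C14 and C17. In one sentence: a rhodium carbenoid generated at C13 opens a furan ring, so that a flat heteroarene becomes the (15Z)-C14–C17 segment and the C13=C14 bond in one step.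

## Logic of the disconnections

16 ⇒ 14 (through 15). No skeletal bond is cut; the C21 alcohol is traced back to a carboxylic acid. The reason is that C13 must carry an acceptor group to serve as a carbene carbon earlier. The forward step must reduce a carboxyl group next to a conjugated lactone, which calls for activation as a mixed anhydride and a mild hydride.

14 ⇒ 13. The O–C(CH3)3 bond of an ester is cut. A tert-butyl ester is chosen because it is removed by acid alone, without base, nucleophile or hydride. The forward step must leave the C8=C9 alkene in place.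

13 ⇒ 12. The C17=C18 bond, the only C=C of the lactone ring, is cut as an intramolecular Horner–Wadsworth–Emmons olefination. The butenolide becomes a C17 ketone carrying a phosphonoacetate ester on the C20 oxygen. The forward step must use a base mild enough not to isomerise the cis-enone.

12 ⇒ 7 + 10 (key). The C13=C14 double bond is cut completely and the C17 carbonyl oxygen is reconnected to C14, which regenerates a furan ring. The whole C14–C20 segment with its Z-alkene collapses to an achiral heteroarene, C13 becomes a diazo carbon, and the two halves of the molecule are joined convergently. The forward step must capture the carbenoid with the furan faster than a 1,2-hydride shift from C12, must attack the free α-position of the furan, and must place the ester anti to C15.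

10 ⇒ 8 + 9. The acyl C–O bond of the phosphonoacetate ester is cut; both pieces are commodity chemicals. The forward step only needs neutral esterification conditions that spare the furfuryl group.

7 ⇒ 6 ⇒ 4 + 5. The C13=N2 unit is traced to an acetyl-activated C13–H (deacylative diazo transfer), and then the C12–C13 bond is cut as an enolate alkylation. This brings C13 and C21 from a four-carbon keto ester and leaves a primary iodide on the decalin side. The forward alkylation must favour substitution over elimination to the conjugated diene.

4 ⇒ 3 ⇒ 2. The C12–I bond and then the C12 oxidation level are adjusted (iodide from alcohol, alcohol from ester). These are routine changes that demand only neutral or non-acidic conditions.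

2 ⇒ 1. The C8–O bond is re-formed and H-9 is restored, closing the γ-lactone. This reaches a commercial material that already holds C5, C10, all four methyl groups, C11 and C12. The forward step must deliver the alkene regioselectively at C8=C9, which is asked of thermodynamic control.

## Other disconnections considered

Alternative 1: the first that comes to mind. Cut C16–C17 and treat C15=C16 as an alkyne. Forward: Sonogashira coupling (Pd(PPh3)2Cl2, CuI) of the terminal enyne A1 with a 4-halobutenolide to the dienynyl butenolide A2, then Z-selective semihydrogenation over Pd/CaCO3 poisoned with Pb(OAc)2 as the key step. The chosen plan is preferred on three grounds: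
- the semihydrogenation has to stop at a triene that is itself a good substrate for further reduction and for isomerisation on the metal surface;
- the C13=C14 geometry of A1 must be built by a separate multistep sequence;
- two stereo-defining operations are needed where the furan opening uses one.

Alternative 2: cut C4–C5 and C9–C10 of the decalin. Forward: proton-initiated cationic bicyclisation of the acyclic triene ester A3 to give 2. The chosen plan is preferred because this step would have to control absolute configuration with a stoichiometric chiral acid and also the position of the terminating elimination (C8=C9 against the Δ7 and exocyclic isomers). Both are already solved by the chiral-pool lactone 1, and the alternative leaves the triene, the real problem, untouched.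

Alternative 3: pericyclic setting of the triene. Forward: a thermal suprafacial [1,5]-hydrogen shift in the vinylallene A4, which moves a hydrogen from C18 to C14 and creates the butenolide C=C, the Z-C15=C16 bond and C13=C14 together. The chosen plan is preferred because the geometry at C13=C14 would depend on which face of the allene receives the hydrogen, that is, on distinguishing CH2OH from CH2CH2R at C13, which are sterically almost equal. In addition, A4 (an allene plus a geometrically defined alkylidene lactone) is harder to make than 7 and 10.

Key step: step 7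

Remark on names: "Dm" stands for the (4aS,8aS)-2,5,5,8a-tetramethyl-3,4,4a,5,6,7,8,8a-octahydronaphthalen-1-yl group (ring B alkene at C8=C9, trans ring fusion, 10β-CH3, 5α-H). Natural (+)-sclareolide, which has this configuration at C5 and C10, is taken as a commercial starting material.

## Route

Step 1
Reactants: 1 (+)-sclareolide
Product: 2 methyl 2-Dm-acetate
Conditions: conc. H2SO4 (0.5 equiv), MeOH, reflux, 36 h
Reagents that add atoms: methanol, CO
Why: Acid-catalysed alkyl–oxygen cleavage of the tertiary lactone (AAL1) gives the C8 cation, C12 is esterified, and a proton is lost (E1); because protonation of the alkene isomers is reversible under these conditions, the mixture should drain into the tetrasubstituted C8=C9 isomer; C5 and C10 are not involved.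

Step 2
Reactants: 2 methyl 2-Dm-acetate
Product: 3 2-Dm-ethanol
Conditions: LiAlH4, THF, 0 °C → rt
Reagents that add atoms: none
Why: Standard LiAlH4 reduction of an ester; the β,γ-alkene is not conjugated and should stay in place.

Step 3
Reactants: 3 2-Dm-ethanol
Product: 4 2-Dm-ethyl iodide
Conditions: I2, PPh3, imidazole, CH2Cl2, 0 °C → rt
Reagents that add atoms: iodine, [I][I]
Why: Appel-type iodination (Garegg–Samuelsson conditions) by SN2 displacement of the alkoxyphosphonium ion at a primary carbon; the buffered, non-acidic medium should leave the tetrasubstituted alkene untouched.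

Step 4
Reactants: 4 2-Dm-ethyl iodide; 5 tert-butyl 3-oxobutanoate (2 equiv)
Product: 6 tert-butyl 2-acetyl-4-Dm-butanoate (both epimers at C2)
Conditions: K2CO3, DMF, 50 °C
Reagents that add atoms: none
Why: Acetoacetic ester alkylation; the soft, weakly basic enolate should favour SN2 at the primary iodide over E2 to the conjugated diene, and the new stereocentre is destroyed in step 5.

Step 5
Reactants: 6 tert-butyl 2-acetyl-4-Dm-butanoate
Product: 7 tert-butyl 2-diazo-4-Dm-butanoate
Conditions: 4-acetamidobenzenesulfonyl azide, DBU, MeCN, 0 °C → rt
Reagents that add atoms: 4-acetamidobenzenesulfonyl azide, CC(=O)Nc1ccc(cc1)S(=O)(=O)N=[N+]=[N-]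
Why: Regitz deacylative diazo transfer: the enolate adds to the sulfonyl azide and the adduct fragments with transfer of the acetyl group to the sulfonamide nitrogen, leaving the α-alkyl-α-diazo ester.

Step 6
Reactants: 8 furan-2-ylmethanol; 9 2-(diethoxyphosphoryl)acetic acid
Product: 10 furan-2-ylmethyl 2-(diethoxyphosphoryl)acetate
Conditions: DCC, DMAP (cat.), CH2Cl2, 0 °C → rt
Reagents that add atoms: none
Why: Steglich esterification under neutral conditions that spare the acid-sensitive furfuryl system.

Step 7
Reactants: 7 tert-butyl 2-diazo-4-Dm-butanoate; 10 furan-2-ylmethyl 2-(diethoxyphosphoryl)acetate (3 equiv)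
Product: 12 tert-butyl (2E,4Z)-7-{[2-(diethoxyphosphoryl)acetyl]oxy}-2-(2-Dm-ethyl)-6-oxohepta-2,4-dienoate, via oxabicyclohexene adduct 11 (not isolated)
Conditions: Rh2(O2CCPh3)4 (1 mol %), CH2Cl2, −78 °C, slow addition of 7 to 10 and catalyst; then warm to 23 °C, dark
Reagents that add atoms: none
Why: The dirhodium tetrakis(triphenylacetate) catalyst turns 7 into an electrophilic carbenoid at C13, which adds to the unsubstituted C4=C5 bond of the furan ring of 10, bonding first to the free α-carbon, to give the donor–acceptor cyclopropane 11; push from the ring oxygen through the enol ether and pull from the ester then break the cyclopropane bond to the former furan β-carbon and the ring C–O bond (a six-electron cycloreversion or its zwitterionic equivalent), unravelling the heteroarene to the dienone 12. The closest known reaction type is the carbenoid ring-opening of furans by diazo esters ("furan unravelling"), which gives (2E,4Z)-6-oxo-2,4-dienoates; here the carbene carbon carries an alkyl chain in addition to the ester. No ring of the product is closed: a cyclopropane is closed transiently by [2+1] addition, and it and the furan are both opened, with relief of ring strain and formation of the C17=O bond paying for the loss of aromaticity. No stereocentre is created in 12, since the three of 11 vanish on opening. The Z geometry of C15=C16 is inherited from the ring, because C14 and C17 were held cis by the furan oxygen. The E geometry of C13=C14 should follow from the ester taking the exo position in the cyclopropanation, with antiperiplanar fragmentation then placing the exo group trans to C15; this is also the thermodynamically preferred arrangement (the ester stays out of the position cis to C15, where allylic strain would twist it out of conjugation), so reversible oxa-6π closure of the cis-dienone, which can exchange only the C13 terminus, would correct any leakage. The step needs capture by the furan to outrun the 1,2-hydride shift from C12, which the bulky carboxylate ligands, the low temperature and the excess of electron-rich furan should secure, and it needs attack at the free α-position, which the 2-substituent directs. The C8=C9 alkene should not compete because it is tetrasubstituted and shielded by C10, and intramolecular addition to it would require a bicyclo[2.1.0]pentane.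

Step 8
Reactants: 12 tert-butyl (2E,4Z)-7-{[2-(diethoxyphosphoryl)acetyl]oxy}-2-(2-Dm-ethyl)-6-oxohepta-2,4-dienoate
Product: 13 tert-butyl (2E,4Z)-2-(2-Dm-ethyl)-5-(5-oxo-2,5-dihydrofuran-3-yl)penta-2,4-dienoate
Conditions: LiCl, i-Pr2NEt, MeCN, 0 °C → rt, dark
Reagents that add atoms: none
Why: Intramolecular Horner–Wadsworth–Emmons olefination under Masamune–Roush conditions: the lithium-chelated phosphonate anion adds to the C17 ketone in a five-membered ring closure and loses diethyl phosphate, forming C17=C18 and the butenolide; the ring fixes the geometry of this alkene and the non-nucleophilic amine should not isomerise the cis-enone.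

Step 9
Reactants: 13 tert-butyl (2E,4Z)-2-(2-Dm-ethyl)-5-(5-oxo-2,5-dihydrofuran-3-yl)penta-2,4-dienoate
Product: 14 (2E,4Z)-2-(2-Dm-ethyl)-5-(5-oxo-2,5-dihydrofuran-3-yl)penta-2,4-dienoic acid
Conditions: CF3CO2H/CH2Cl2 (1:4), 0 °C, dark
Reagents that add atoms: none
Why: Acidolysis of the tert-butyl ester with loss of isobutene needs no base, nucleophile or hydride, which the lactone and the Z-diene would not tolerate; brief exposure at 0 °C should leave the thermodynamically placed C8=C9 alkene where it is.

Step 10
Reactants: 14 (2E,4Z)-2-(2-Dm-ethyl)-5-(5-oxo-2,5-dihydrofuran-3-yl)penta-2,4-dienoic acid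
Product: 16 4-[(1Z,3E)-4-(hydroxymethyl)-6-Dm-hexa-1,3-dien-1-yl]furan-2(5H)-one, via mixed carbonic anhydride 15 (not isolated)
Conditions: i-BuOCOCl, N-methylmorpholine, THF, −20 °C; then NaBH4, MeOH, −20 → 0 °C, dark
Reagents that add atoms: none
Why: Chemoselective reduction of a carboxylic acid through its mixed carbonic anhydride: borohydride should attack the activated acyl carbon much faster than the lactone carbonyl and give the allylic alcohol by 1,2-reduction; neither alkene geometry and neither stereocentre is touched.

## Compound list

1 | (+)-sclareolide, (3aR,5aS,9aS,9bR)-3a,6,6,9a-tetramethyldecahydronaphtho[2,1-b]furan-2(1H)-one | O=C1C[C@@H]2[C@@]3(C)CCCC(C)(C)[C@@H]3CC[C@@]2(C)O1 | starting material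
2 | methyl 2-[(4aS,8aS)-2,5,5,8a-tetramethyl-3,4,4a,5,6,7,8,8a-octahydronaphthalen-1-yl]acetate (methyl 2-Dm-acetate) | CC1=C(CC(=O)OC)[C@@]2(C)CCCC(C)(C)[C@@H]2CC1 | intermediate
3 | 2-Dm-ethanol | CC1=C(CCO)[C@@]2(C)CCCC(C)(C)[C@@H]2CC1 | intermediate
4 | 2-Dm-ethyl iodide | CC1=C(CCI)[C@@]2(C)CCCC(C)(C)[C@@H]2CC1 | intermediate
5 | tert-butyl 3-oxobutanoate | CC(=O)CC(=O)OC(C)(C)C | starting material
6 | tert-butyl 2-acetyl-4-Dm-butanoate (both epimers at C2) | CC1=C(CCC(C(C)=O)C(=O)OC(C)(C)C)[C@@]2(C)CCCC(C)(C)[C@@H]2CC1 | intermediate
7 | tert-butyl 2-diazo-4-Dm-butanoate | CC1=C(CCC(=[N+]=[N-])C(=O)OC(C)(C)C)[C@@]2(C)CCCC(C)(C)[C@@H]2CC1 | intermediate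
8 | furan-2-ylmethanol | OCc1ccco1 | starting material
9 | 2-(diethoxyphosphoryl)acetic acid | CCOP(=O)(CC(=O)O)OCC | starting material
10 | furan-2-ylmethyl 2-(diethoxyphosphoryl)acetate | CCOP(=O)(CC(=O)OCc1ccco1)OCC | intermediate
11 | tert-butyl 3-({[2-(diethoxyphosphoryl)acetyl]oxy}methyl)-6-(2-Dm-ethyl)-2-oxabicyclo[3.1.0]hex-3-ene-6-carboxylate (mixture of diastereomers at the three cyclopropane carbons, which are lost on opening) | CC1=C(CCC2(C(=O)OC(C)(C)C)C3C=C(COC(=O)CP(=O)(OCC)OCC)OC23)[C@@]4(C)CCCC(C)(C)[C@@H]4CC1 | intermediate (not isolated)
12 | tert-butyl (2E,4Z)-7-{[2-(diethoxyphosphoryl)acetyl]oxy}-2-(2-Dm-ethyl)-6-oxohepta-2,4-dienoate | CC1=C(CC/C(=C\C=C/C(=O)COC(=O)CP(=O)(OCC)OCC)C(=O)OC(C)(C)C)[C@@]2(C)CCCC(C)(C)[C@@H]2CC1 | intermediate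
13 | tert-butyl (2E,4Z)-2-(2-Dm-ethyl)-5-(5-oxo-2,5-dihydrofuran-3-yl)penta-2,4-dienoate | CC1=C(CC/C(=C\C=C/C2=CC(=O)OC2)C(=O)OC(C)(C)C)[C@@]3(C)CCCC(C)(C)[C@@H]3CC1 | intermediate
14 | (2E,4Z)-2-(2-Dm-ethyl)-5-(5-oxo-2,5-dihydrofuran-3-yl)penta-2,4-dienoic acid | CC1=C(CC/C(=C\C=C/C2=CC(=O)OC2)C(O)=O)[C@@]3(C)CCCC(C)(C)[C@@H]3CC1 | intermediate
15 | (2E,4Z)-2-(2-Dm-ethyl)-5-(5-oxo-2,5-dihydrofuran-3-yl)penta-2,4-dienoic isobutyl carbonic anhydride | CC1=C(CC/C(=C\C=C/C2=CC(=O)OC2)C(=O)OC(=O)OCC(C)C)[C@@]3(C)CCCC(C)(C)[C@@H]3CC1 | intermediate (not isolated)
16 | 4-[(1Z,3E)-4-(hydroxymethyl)-6-[(4aS,8aS)-2,5,5,8a-tetramethyl-3,4,4a,5,6,7,8,8a-octahydronaphthalen-1-yl]hexa-1,3-dien-1-yl]furan-2(5H)-one | CC1=C(CC/C(=C\C=C/C2=CC(=O)OC2)CO)[C@@]2(C)CCCC(C)(C)[C@@H]2CC1 | target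

## Step count and risks

Total step count: 10. Longest linear sequence: 9 steps (1 to 16 through steps 1–5 and 7–10); step 6 is a one-step side branch.

Step 7 (key step). What may go wrong:
- the 1,2-hydride shift from C12 in the alkyl carbenoid may outrun intermolecular capture by the furan;
- proton transfer in the zwitterion may lead to formal C–H alkylation of the furan instead of ring-opening;
- the geometry at C13=C14 may erode if the ester does not take the exo position;
- the cis-enone may isomerise from Z to E on handling.

Fallback (sets out from 4, returns at 13), all by established olefination and cross-coupling chemistry. Compound 4 would alkylate the sodium salt of commercial tert-butyl diethylphosphonoacetate (NaH, DMF) to give tert-butyl 2-(diethoxyphosphoryl)-4-Dm-butanoate F1. In parallel, commercial ethyl (Z)-3-iodoacrylate would be reduced with i-Bu2AlH at −78 °C to (Z)-3-iodoprop-2-enal F2. Horner–Wadsworth–Emmons olefination of F2 with the anion of F1 (NaH, THF, −78 → 0 °C) should give tert-butyl (2E,4Z)-5-iodo-2-(2-Dm-ethyl)penta-2,4-dienoate F3; the E-selectivity usual for α-substituted phosphonoacetates puts the ester trans to C15. Stille coupling of F3 with 4-(tributylstannyl)furan-2(5H)-one F4 (Pd2(dba)3, AsPh3, CuI, DMF, rt), which proceeds with retention of both geometries, would deliver 13. F4 would be prepared from commercial 4-bromofuran-2(5H)-one and (Bu3Sn)2 with Pd(PPh3)4.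

Step 1. What may go wrong: incomplete equilibration may leave the Δ7 and exocyclic alkene isomers, the lactone may re-close, and cationic 1,2-shifts may occur along C8–C9–C10 under the acidic conditions.

Fallback (sets out from 1, returns at 3), which fixes the alkene position by structure and not by equilibrium. The lactone enolate (LiN(i-Pr)2, THF, −78 °C) would be selenenylated with PhSeBr on the face syn to H-9 to give 11α-(phenylselanyl)sclareolide F5. Oxidation (H2O2, pyridine, CH2Cl2, 0 °C) and syn-elimination of the selenoxide toward the only β-hydrogen, H-9, would give the C9=C11 butenolide 9(11)-dehydrosclareolide F6. Reductive cleavage of its allylic C8–O bond with SmI2 (THF/HMPA, t-BuOH) and α-protonation of the resulting dienolate at C11 would give 2-Dm-acetic acid F7, in which the alkene can only lie between C8 and C9. LiAlH4 reduction of F7 gives 3.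

Step 8. What may go wrong: base-mediated Z to E isomerisation of the enone, intramolecular Michael addition of the phosphonate anion competing with olefination, and acyl migration at the α-acyloxy ketone.

Fallback (sets out from 7, returns at 13), which closes the lactone under neutral conditions. Compound 8 would be silylated (t-BuMe2SiCl, imidazole) to 2-{[(tert-butyldimethylsilyl)oxy]methyl}furan F8. The carbenoid ring-opening of step 7, run with F8 in place of 10, should give tert-butyl (2E,4Z)-7-[(tert-butyldimethylsilyl)oxy]-2-(2-Dm-ethyl)-6-oxohepta-2,4-dienoate F9. Desilylation with HF·pyridine in THF would free tert-butyl (2E,4Z)-7-hydroxy-2-(2-Dm-ethyl)-6-oxohepta-2,4-dienoate F10. The Bestmann ylide Ph3P=C=C=O in toluene at 60 °C would then acylate the hydroxyl group and close the ring by intramolecular Wittig reaction to 13.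

Steps 9 and 10. What may go wrong: acid-induced migration of the C8=C9 alkene during ester cleavage, and conjugate hydride delivery to the trienyl lactone or hydride attack at the carbonate carbonyl of the anhydride during reduction.

Fallback (sets out from 13, returns at 16), which masks the lactone as an aromatic silyloxyfuran so that a strong hydride can be used on the ester. Compound 13 would be treated with i-Pr3SiOSO2CF3 and Et3N (CH2Cl2, 0 °C) to give tert-butyl (2E,4Z)-2-(2-Dm-ethyl)-5-{5-[(triisopropylsilyl)oxy]furan-3-yl}penta-2,4-dienoate F11. Reduction of the tert-butyl ester with i-Bu2AlH (CH2Cl2, −78 → 0 °C) would give (2E,4Z)-2-(2-Dm-ethyl)-5-{5-[(triisopropylsilyl)oxy]furan-3-yl}penta-2,4-dien-1-ol F12. Hydrolysis of the silyl enol ether with dilute aqueous HCl in THF at 0 °C, with protonation at the former C20, would return the butenolide and give 16.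

## Further compounds

F1 | step 7 | tert-butyl 2-(diethoxyphosphoryl)-4-Dm-butanoate | CC1=C(CCC(C(=O)OC(C)(C)C)P(=O)(OCC)OCC)[C@@]2(C)CCCC(C)(C)[C@@H]2CC1
F2 | step 7 | (Z)-3-iodoprop-2-enal | O=C/C=C\I
F3 | step 7 | tert-butyl (2E,4Z)-5-iodo-2-(2-Dm-ethyl)penta-2,4-dienoate | CC1=C(CC/C(=C\C=C/I)C(=O)OC(C)(C)C)[C@@]2(C)CCCC(C)(C)[C@@H]2CC1
F4 | step 7 | 4-(tributylstannyl)furan-2(5H)-one | CCCC[Sn](CCCC)(CCCC)C1=CC(=O)OC1
F5 | step 1 | 11α-(phenylselanyl)sclareolide (selenium syn to H-9) | O=C1[C@@H]([Se]c2ccccc2)[C@@H]2[C@@]3(C)CCCC(C)(C)[C@@H]3CC[C@@]2(C)O1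
F6 | step 1 | 9(11)-dehydrosclareolide (C9=C11 butenolide) | O=C1C=C2[C@@]3(C)CCCC(C)(C)[C@@H]3CC[C@@]2(C)O1
F7 | step 1 | 2-Dm-acetic acid | CC1=C(CC(O)=O)[C@@]2(C)CCCC(C)(C)[C@@H]2CC1
F8 | step 8 | 2-{[(tert-butyldimethylsilyl)oxy]methyl}furan | CC(C)(C)[Si](C)(C)OCc1ccco1
F9 | step 8 | tert-butyl (2E,4Z)-7-[(tert-butyldimethylsilyl)oxy]-2-(2-Dm-ethyl)-6-oxohepta-2,4-dienoate | CC1=C(CC/C(=C\C=C/C(=O)CO[Si](C)(C)C(C)(C)C)C(=O)OC(C)(C)C)[C@@]2(C)CCCC(C)(C)[C@@H]2CC1
F10 | step 8 | tert-butyl (2E,4Z)-7-hydroxy-2-(2-Dm-ethyl)-6-oxohepta-2,4-dienoate | CC1=C(CC/C(=C\C=C/C(=O)CO)C(=O)OC(C)(C)C)[C@@]2(C)CCCC(C)(C)[C@@H]2CC1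
F11 | step 10 | tert-butyl (2E,4Z)-2-(2-Dm-ethyl)-5-{5-[(triisopropylsilyl)oxy]furan-3-yl}penta-2,4-dienoate | CC1=C(CC/C(=C\C=C/c2coc(O[Si](C(C)C)(C(C)C)C(C)C)c2)C(=O)OC(C)(C)C)[C@@]3(C)CCCC(C)(C)[C@@H]3CC1
F12 | step 10 | (2E,4Z)-2-(2-Dm-ethyl)-5-{5-[(triisopropylsilyl)oxy]furan-3-yl}penta-2,4-dien-1-ol | CC1=C(CC/C(=C\C=C/c2coc(O[Si](C(C)C)(C(C)C)C(C)C)c2)CO)[C@@]3(C)CCCC(C)(C)[C@@H]3CC1
A1 | alternative 1 | (E)-2-(2-Dm-ethyl)pent-2-en-4-yn-1-ol | CC1=C(CC/C(=C\C#C)CO)[C@@]2(C)CCCC(C)(C)[C@@H]2CC1
A2 | alternative 1 | 4-[(E)-4-(hydroxymethyl)-6-Dm-hex-3-en-1-yn-1-yl]furan-2(5H)-one | CC1=C(CC/C(=C\C#CC2=CC(=O)OC2)CO)[C@@]3(C)CCCC(C)(C)[C@@H]3CC1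
A3 | alternative 2 | methyl (3E,7E)-4,8,12-trimethyltrideca-3,7,11-trienoate | COC(=O)C/C=C(\C)CC/C=C(\C)CCC=C(C)C
A4 | alternative 3 | (4E)-4-[4-(hydroxymethyl)-6-Dm-hexa-2,3-dien-1-ylidene]dihydrofuran-2(3H)-one (allene axis undefined) | CC1=C(CCC(CO)=C=C/C=C2\CC(=O)OC2)[C@@]3(C)CCCC(C)(C)[C@@H]3CC1
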